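**Plan**

1. Retrosynthesis first removes the late heteroatom decoration: the methyl on the N-oxygen, the C4 oxygen (brought in through N-oxide and nitro chemistry) and the oxidation level of the C2 side chain (CH2OH back to CO2Me).
2. In the resulting pyridine, ring A (N1, C2, C3, C4, C4a, C8a) shares the C4a–C8a bond with carbocycle B (C4a, C5, C6, C7, C8, C8a) and C4 carries only hydrogen. Cutting C4a–C8a and C3–C4 therefore gives a 1,2,4-triazine whose C3 is C8a, tied through C8–C7–C6–C5 to a terminal alkyne (C4a≡C4).
3. The triazine is cut into a chain imidate (C8a), dimethyl aminomalonate (N1, C2 with its ester, C3) and hydrazine (the two nitrogens later lost as N2).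
4. The chain is cut at C5: allylation of a decanoyl imide, cross-metathesis with acrylonitrile (C8 and C8a), and conversion of the acyl carbon into the alkyne.
5. Forward order: chain (steps 1–7), triazine (steps 8–12), rings A and B together (step 13), then C4 oxygen, CH2OH and N–OCH3 (steps 14–19).
6. The only stereocentre, C5 (R), is set in step 2 by the (S)-benzyl oxazolidinone and is not touched afterwards.

Key step: step 13

Remark: locants N1–C8a are those of the quinoline skeleton of the target; 8 is expected as an E/Z mixture, 17 as a mixture of epimers at its ring C5 and 21 as a pair of bridgehead diastereomers, which is without consequence because each of these elements disappears in the following transformation.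

**Route**

Step 1
Reactants: 1 (S)-4-benzyl-1,3-oxazolidin-2-one; 2 decanoyl chloride
Product: 3 (4S)-4-benzyl-3-decanoyl-1,3-oxazolidin-2-one
Conditions: Et3N, DMAP (cat.), CH2Cl2, 0 °C → rt
Reagents that add atoms: none
Why: N-acylation of the oxazolidinone by the acid chloride under DMAP catalysis (nucleophilic acyl substitution) is routine and leaves the C4 benzyl centre untouched.

Step 2
Reactants: 3 (4S)-4-benzyl-3-decanoyl-1,3-oxazolidin-2-one; 4 allyl bromide
Product: 6 (4S)-4-benzyl-3-[(2R)-2-octylpent-4-enoyl]-1,3-oxazolidin-2-one, via sodium Z-enolate 5 (not isolated)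
Conditions: NaN(SiMe3)2, THF, −78 °C; then 4, −78 → −40 °C
Reagents that add atoms: none
Why: Evans asymmetric alkylation, in which the chelated sodium Z-enolate 5 is shielded on one face by the C4 benzyl group so that allyl bromide should enter from the other face and set the future C5 as (R), the minor diastereomer being removable by chromatography.

Step 3
Reactants: 6 (4S)-4-benzyl-3-[(2R)-2-octylpent-4-enoyl]-1,3-oxazolidin-2-one; 7 acrylonitrile
Product: 8 (4S)-4-benzyl-3-[(2R)-5-cyano-2-octylpent-4-enoyl]-1,3-oxazolidin-2-one (E/Z mixture)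
Conditions: 7 (5 equiv), second-generation Hoveyda–Grubbs catalyst RuCl2(H2IMes)(=CH–C6H4-2-OiPr) (5 mol %), CH2Cl2, 40 °C
Reagents that add atoms: none
Why: Olefin cross-metathesis of the terminal alkene with excess electron-poor acrylonitrile under a phosphine-free ruthenium carbene should give the cross product with loss of ethene, and its geometry does not matter because the double bond is saturated next.

Step 4
Reactants: 8 (4S)-4-benzyl-3-[(2R)-5-cyano-2-octylpent-4-enoyl]-1,3-oxazolidin-2-one
Product: 9 (4S)-4-benzyl-3-[(2R)-5-cyano-2-octylpentanoyl]-1,3-oxazolidin-2-one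
Conditions: H2 (1 atm), Pd/C (10 wt% Pd on carbon), EtOAc, rt
Reagents that add atoms: none
Why: Heterogeneous catalytic hydrogenation saturates the conjugated C=C far faster than it attacks a nitrile or a C-benzyl group at 1 atm in a neutral aprotic solvent.

Step 5
Reactants: 9 (4S)-4-benzyl-3-[(2R)-5-cyano-2-octylpentanoyl]-1,3-oxazolidin-2-one
Product: 10 (5R)-5-(hydroxymethyl)tridecanenitrile
Conditions: LiBH4, THF, 0 °C → rt
Reagents that add atoms: none
Why: Reductive cleavage of the N-acyl oxazolidinone by hydride attack at the exocyclic carbonyl gives the primary alcohol without epimerisation, returns the auxiliary and leaves the nitrile alone.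

Step 6
Reactants: 10 (5R)-5-(hydroxymethyl)tridecanenitrile
Product: 11 (5R)-5-formyltridecanenitrile
Conditions: Dess–Martin periodinane, CH2Cl2, 0 °C → rt
Reagents that add atoms: none
Why: Dess–Martin oxidation stops at the aldehyde under nearly neutral conditions that should not enolise the α-branched centre.

Step 7
Reactants: 11 (5R)-5-formyltridecanenitrile
Product: 12 (5R)-5-ethynyltridecanenitrile
Conditions: dimethyl (1-diazo-2-oxopropyl)phosphonate, K2CO3, MeOH, 0 °C → rt
Reagents that add atoms: dimethyl (1-diazo-2-oxopropyl)phosphonate, COP(=O)(OC)C(=[N+]=[N-])C(C)=O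
Why: Seyferth–Gilbert homologation in its Ohira–Bestmann form (olefination to a diazoalkene, loss of N2, 1,2-hydrogen shift) turns CHO into C≡CH under carbonate conditions that α-alkyl-branched aldehydes normally tolerate without epimerisation.

Step 8
Reactants: 12 (5R)-5-ethynyltridecanenitrile
Product: 13 methyl (5R)-5-ethynyltridecanimidate hydrochloride
Conditions: HCl (4 M in dioxane), MeOH (1.2 equiv), Et2O, 0 °C
Reagents that add atoms: methanol, CO; hydrogen chloride, Cl
Why: Pinner reaction, in which anhydrous HCl activates the nitrile for addition of methanol, while a terminal alkyne is inert to HCl at 0 °C.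

Step 9
Reactants: 13 methyl (5R)-5-ethynyltridecanimidate hydrochloride; 14 dimethyl aminomalonate hydrochloride
Product: 17 methyl 3-[(4R)-4-ethynyldodecyl]-6-oxo-1,4,5,6-tetrahydro-1,2,4-triazine-5-carboxylate, via N-malonyl imidate 15 (not isolated), via amidrazone 16 (not isolated)
Conditions: Et3N (1 equiv), CH2Cl2, 0 °C → rt; then N2H4·H2O (1 equiv), MeOH, 0 → 40 °C
Reagents that add atoms: hydrazine (as hydrate), NN
Why: This is the imidate/α-amino ester/hydrazine construction of 4,5-dihydro-1,2,4-triazin-6(1H)-ones, in which the amine exchanges with the imidate nitrogen to give 15, hydrazine displaces methoxide to give amidrazone 16, and the terminal NH2 of 16 acylates on one ester in a 6-exo-trig closure, so that the amino nitrogen is fixed as triazine N4 and the remaining ester sits on triazine C5.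

Step 10
Reactants: 17 methyl 3-[(4R)-4-ethynyldodecyl]-6-oxo-1,4,5,6-tetrahydro-1,2,4-triazine-5-carboxylate
Product: 18 methyl 3-[(4R)-4-ethynyldodecyl]-6-oxo-1,6-dihydro-1,2,4-triazine-5-carboxylate
Conditions: DDQ, 1,4-dioxane, rt
Reagents that add atoms: none
Why: Dehydrogenation by DDQ (hydride abstraction from the doubly activated ring C5–H, then loss of the N4 proton) should form the N4=C5 bond easily and leave the alkyne alone.

Step 11
Reactants: 18 methyl 3-[(4R)-4-ethynyldodecyl]-6-oxo-1,6-dihydro-1,2,4-triazine-5-carboxylate
Product: 19 methyl 6-chloro-3-[(4R)-4-ethynyldodecyl]-1,2,4-triazine-5-carboxylate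
Conditions: POCl3, 80 °C
Reagents that add atoms: phosphoryl chloride, O=P(Cl)(Cl)Cl
Why: Deoxychlorination of the cyclic amide through its O-dichlorophosphate, as practised on pyridazinones and on triazinone carboxylates, puts a leaving group on triazine C6 so that the methoxy group can later be placed on carbon without ambiguity.

Step 12
Reactants: 19 methyl 6-chloro-3-[(4R)-4-ethynyldodecyl]-1,2,4-triazine-5-carboxylate
Product: 20 methyl 3-[(4R)-4-ethynyldodecyl]-6-methoxy-1,2,4-triazine-5-carboxylate
Conditions: NaOMe (1.05 equiv), MeOH, −10 → 0 °C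
Reagents that add atoms: sodium methoxide, [Na+].[O-]C
Why: Nucleophilic aromatic substitution (addition–elimination) at triazine C6, activated by the neighbouring ring nitrogen and the ortho ester, gives the methyl ether regiospecifically and avoids the N1-methylation that direct alkylation of 18 would risk.

Step 13
Reactants: 20 methyl 3-[(4R)-4-ethynyldodecyl]-6-methoxy-1,2,4-triazine-5-carboxylate
Product: 22 methyl (5R)-3-methoxy-5-octyl-5,6,7,8-tetrahydroquinoline-2-carboxylate, via diazene-bridged cycloadduct 21 (not isolated)
Conditions: 1,2,4-trichlorobenzene (0.01 M), 200 °C, Ar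
Reagents that add atoms: none
Why: On heating, the tethered alkyne (2π) should add across C3 and C6 of the electron-poor triazine (4π) in an intramolecular inverse-electron-demand Diels–Alder reaction to give adduct 21, which at this temperature expels N2 by retro-[4+2] and becomes the pyridine. The closest known reaction type is the thermal intramolecular cycloaddition of 3-(alk-ω-ynyl)-1,2,4-triazines to cycloalka[b]pyridines, which includes 5,6,7,8-tetrahydroquinolines from four-carbon tethers. Ring B closes in the cycloaddition itself, as a six-membered carbocycle, by formation of C4a–C8a through the all-carbon tether C5–C8; ring A closes in the same event by formation of C3–C4 and becomes aromatic when N2 leaves. No stereocentre is created in the product, since both bridgehead carbons of 21 end up sp2, and C5 is carried through unchanged because neither acid nor base is present and a propargylic C–H has no thermal path to inversion. The step needs regioselectivity (addition across C3/C6 and not across C5/N2 of the triazine) and a rate that outruns decomposition. The first is enforced by the tether, which lets the inner alkyne carbon reach only the triazine carbon that bears the chain, and the second is helped by the ester on the triazine, which lowers its LUMO and offsets the donor methoxy group, by the branch at the propargylic carbon, which favours the folded conformer, and by high dilution, which suppresses intermolecular addition.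

Step 14
Reactants: 22 methyl (5R)-3-methoxy-5-octyl-5,6,7,8-tetrahydroquinoline-2-carboxylate
Product: 23 methyl (5R)-3-methoxy-5-octyl-5,6,7,8-tetrahydroquinoline-2-carboxylate 1-oxide
Conditions: mCPBA, ClCH2CH2Cl, 50 °C
Reagents that add atoms: 3-chloroperbenzoic acid (mCPBA), OOC(=O)c1cccc(Cl)c1
Why: N-oxidation by electrophilic oxygen transfer from the peracid to the pyridine nitrogen should proceed on gentle warming, and the molecule holds no other oxidisable group.

Step 15
Reactants: 23 methyl (5R)-3-methoxy-5-octyl-5,6,7,8-tetrahydroquinoline-2-carboxylate 1-oxide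
Product: 24 methyl (5R)-3-methoxy-4-nitro-5-octyl-5,6,7,8-tetrahydroquinoline-2-carboxylate 1-oxide
Conditions: fuming HNO3, conc. H2SO4, 70 °C; quench on ice
Reagents that add atoms: nitric acid, O[N+](=O)[O-]
Why: Electrophilic nitration of a pyridine N-oxide goes para to the N-oxide, here also ortho to the methoxy group and at the only free ring position, and an aryl methyl ester withstands mixed acid when the quench is cold.

Step 16
Reactants: 24 methyl (5R)-3-methoxy-4-nitro-5-octyl-5,6,7,8-tetrahydroquinoline-2-carboxylate 1-oxide
Product: 26 benzyl (5R)-4-(benzyloxy)-3-methoxy-5-octyl-5,6,7,8-tetrahydroquinoline-2-carboxylate 1-oxide, via methyl ester benzyl ether 25 (not isolated)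
Conditions: NaH (1.5 equiv), BnOH (solvent), 0 °C → rt
Reagents that add atoms: benzyl alcohol (as sodium benzyl oxide), OCc1ccccc1
Why: Nucleophilic aromatic substitution of the 4-nitro group of a pyridine N-oxide by alkoxide should be complete at low temperature before deprotonation at C5 becomes significant, and the alkoxide-catalysed transesterification that follows in benzyl alcohol converges on the single benzyl ester.

Step 17
Reactants: 26 benzyl (5R)-4-(benzyloxy)-3-methoxy-5-octyl-5,6,7,8-tetrahydroquinoline-2-carboxylate 1-oxide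
Product: 27 [(5R)-4-(benzyloxy)-3-methoxy-5-octyl-1-oxido-5,6,7,8-tetrahydroquinolin-1-ium-2-yl]methanol
Conditions: LiBH4, THF, 0 °C → rt
Reagents that add atoms: none
Why: Hydride reduction of the ester, activated by the adjacent N-oxide, should give the primary alcohol while the N-oxide and the benzyl ether are inert to borohydride.

Step 18
Reactants: 27 [(5R)-4-(benzyloxy)-3-methoxy-5-octyl-1-oxido-5,6,7,8-tetrahydroquinolin-1-ium-2-yl]methanol
Product: 28 (5R)-1-hydroxy-2-(hydroxymethyl)-3-methoxy-5-octyl-5,6,7,8-tetrahydroquinolin-4(1H)-one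
Conditions: H2 (1 atm), Pd/C (10 wt% Pd on carbon), EtOH, rt, stopped after 1 equiv of H2
Reagents that add atoms: none
Why: Catalytic hydrogenolysis of the benzyl ether frees the 4-hydroxypyridine N-oxide, which rests as its N-hydroxy-4-pyridone tautomer, and stopping at one equivalent should spare the N–O bond.

Step 19
Reactants: 28 (5R)-1-hydroxy-2-(hydroxymethyl)-3-methoxy-5-octyl-5,6,7,8-tetrahydroquinolin-4(1H)-one
Product: 29 (5R)-2-(hydroxymethyl)-1,3-dimethoxy-5-octyl-5,6,7,8-tetrahydroquinolin-4(1H)-one
Conditions: MeI (1.2 equiv), K2CO3, DMF, rt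
Reagents that add atoms: iodomethane, CI
Why: SN2 O-alkylation of the acidic N-hydroxy group, which carbonate deprotonates while the primary alcohol stays neutral, is expected on the N-oxygen, as is usual for 1-hydroxy-4-pyridone anions with alkyl halides.

**Compound list**

1 | (S)-4-benzyl-1,3-oxazolidin-2-one | O=C1OC[C@H](Cc2ccccc2)N1 | starting material
2 | decanoyl chloride | CCCCCCCCCC(=O)Cl | starting material
3 | (4S)-4-benzyl-3-decanoyl-1,3-oxazolidin-2-one | CCCCCCCCCC(=O)N1[C@@H](Cc2ccccc2)COC1=O | intermediate
4 | allyl bromide | C=CCBr | starting material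
5 | sodium Z-enolate of 3 (formed in the flask) | CCCCCCCC/C=C(\[O-])N1[C@@H](Cc2ccccc2)COC1=O.[Na+] | intermediate
6 | (4S)-4-benzyl-3-[(2R)-2-octylpent-4-enoyl]-1,3-oxazolidin-2-one | CCCCCCCC[C@H](CC=C)C(=O)N1[C@@H](Cc2ccccc2)COC1=O | intermediate
7 | acrylonitrile | C=CC#N | starting material
8 | (4S)-4-benzyl-3-[(2R)-5-cyano-2-octylpent-4-enoyl]-1,3-oxazolidin-2-one (E/Z mixture) | CCCCCCCC[C@H](CC=CC#N)C(=O)N1[C@@H](Cc2ccccc2)COC1=O | intermediate
9 | (4S)-4-benzyl-3-[(2R)-5-cyano-2-octylpentanoyl]-1,3-oxazolidin-2-one | CCCCCCCC[C@H](CCCC#N)C(=O)N1[C@@H](Cc2ccccc2)COC1=O | intermediate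
10 | (5R)-5-(hydroxymethyl)tridecanenitrile | CCCCCCCC[C@H](CCCC#N)CO | intermediate
11 | (5R)-5-formyltridecanenitrile | CCCCCCCC[C@H](CCCC#N)C=O | intermediate
12 | (5R)-5-ethynyltridecanenitrile | CCCCCCCC[C@H](CCCC#N)C#C | intermediate
13 | methyl (5R)-5-ethynyltridecanimidate hydrochloride | CCCCCCCC[C@H](CCCC(=N)OC)C#C.Cl | intermediate
14 | dimethyl aminomalonate hydrochloride | COC(=O)C(N)C(=O)OC.Cl | starting material
15 | dimethyl 2-{[(5R)-5-ethynyl-1-methoxytridecylidene]amino}propanedioate (formed in the flask) | CCCCCCCC[C@H](CCCC(OC)=NC(C(=O)OC)C(=O)OC)C#C | intermediate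
16 | dimethyl 2-{[(5R)-5-ethynyl-1-hydrazinylidenetridecyl]amino}propanedioate, the amidrazone (formed in the flask) | CCCCCCCC[C@H](CCCC(=NN)NC(C(=O)OC)C(=O)OC)C#C | intermediate
17 | methyl 3-[(4R)-4-ethynyldodecyl]-6-oxo-1,4,5,6-tetrahydro-1,2,4-triazine-5-carboxylate (epimers at ring C5) | CCCCCCCC[C@H](CCCC1=NNC(=O)C(C(=O)OC)N1)C#C | intermediate
18 | methyl 3-[(4R)-4-ethynyldodecyl]-6-oxo-1,6-dihydro-1,2,4-triazine-5-carboxylate | CCCCCCCC[C@H](CCCc1nc(C(=O)OC)c(=O)[nH]n1)C#C | intermediate
19 | methyl 6-chloro-3-[(4R)-4-ethynyldodecyl]-1,2,4-triazine-5-carboxylate | CCCCCCCC[C@H](CCCc1nnc(Cl)c(C(=O)OC)n1)C#C | intermediate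
20 | methyl 3-[(4R)-4-ethynyldodecyl]-6-methoxy-1,2,4-triazine-5-carboxylate | CCCCCCCC[C@H](CCCc1nnc(OC)c(C(=O)OC)n1)C#C | intermediate
21 | [4+2] adduct of 20: 2,3,5-triazabicyclo[2.2.2]octa-2,5,7-triene with N=N bridge, fused at its C=C to ring B, (R) at the octyl-bearing carbon (formed in the flask) | CCCCCCCC[C@@H]1CCCC23N=NC(OC)(C=C12)C(C(=O)OC)=N3 | intermediate
22 | methyl (5R)-3-methoxy-5-octyl-5,6,7,8-tetrahydroquinoline-2-carboxylate | CCCCCCCC[C@@H]1CCCc2c1cc(OC)c(C(=O)OC)n2 | intermediate
23 | methyl (5R)-3-methoxy-5-octyl-5,6,7,8-tetrahydroquinoline-2-carboxylate 1-oxide | CCCCCCCC[C@@H]1CCCc2c1cc(OC)c(C(=O)OC)[n+]2[O-] | intermediate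
24 | methyl (5R)-3-methoxy-4-nitro-5-octyl-5,6,7,8-tetrahydroquinoline-2-carboxylate 1-oxide | CCCCCCCC[C@@H]1CCCc2c1c([N+](=O)[O-])c(OC)c(C(=O)OC)[n+]2[O-] | intermediate
25 | methyl (5R)-4-(benzyloxy)-3-methoxy-5-octyl-5,6,7,8-tetrahydroquinoline-2-carboxylate 1-oxide (formed in the flask) | CCCCCCCC[C@@H]1CCCc2c1c(OCc3ccccc3)c(OC)c(C(=O)OC)[n+]2[O-] | intermediate
26 | benzyl (5R)-4-(benzyloxy)-3-methoxy-5-octyl-5,6,7,8-tetrahydroquinoline-2-carboxylate 1-oxide | CCCCCCCC[C@@H]1CCCc2c1c(OCc3ccccc3)c(OC)c(C(=O)OCc3ccccc3)[n+]2[O-] | intermediate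
27 | [(5R)-4-(benzyloxy)-3-methoxy-5-octyl-1-oxido-5,6,7,8-tetrahydroquinolin-1-ium-2-yl]methanol | CCCCCCCC[C@@H]1CCCc2c1c(OCc3ccccc3)c(OC)c(CO)[n+]2[O-] | intermediate
28 | (5R)-1-hydroxy-2-(hydroxymethyl)-3-methoxy-5-octyl-5,6,7,8-tetrahydroquinolin-4(1H)-one | CCCCCCCC[C@@H]1CCCc2c1c(=O)c(OC)c(CO)n2O | intermediate
29 | (5R)-2-(hydroxymethyl)-1,3-dimethoxy-5-octyl-5,6,7,8-tetrahydroquinolin-4(1H)-one | CCCCCCCC[C@@H]1CCCc2c1c(=O)c(OC)c(CO)n2OC | target

**Step count and risks**

Total step count: 19. Longest linear sequence: 19 steps (from 1 and 2 to 29).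

Steps most likely to fail:

Step 9. The weakly nucleophilic aminomalonate may exchange slowly with the imidate, and an amidine formed along the way may close onto an ester to a five-membered hydroxyimidazole instead of the six-membered ring. The fallback for step 9 sets out from 13 and builds the same C–N bond as an amide first. Mild hydrolysis of the imidate salt (H2O, THF, rt) would give methyl (5R)-5-ethynyltridecanoate F1, which LiOH (THF/H2O) would saponify to (5R)-5-ethynyltridecanoic acid F2, ready for coupling. Carbodiimide coupling of this acid with 14 (EDC·HCl, HOBt, iPr2NEt, CH2Cl2) would give dimethyl 2-[(5R)-5-ethynyltridecanamido]propanedioate F3, which Lawesson's reagent (THF, 50 °C) would turn into dimethyl 2-[(5R)-5-ethynyltridecanethioamido]propanedioate F4, the thioamide. Hydrazine hydrate (MeOH, 0 °C → rt) would then displace sulfur from this thioamide to give amidrazone 16, which closes to 17, where the route is rejoined.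

Step 13. The donor methoxy group on the triazine raises its LUMO, so the cycloaddition may be slow enough for thermal decomposition or alkyne oligomerisation to compete. The fallback for step 13 sets out from 19 and moves the introduction of the methoxy group behind the ring closure. The more electron-poor chloro-triazine 19 would be heated instead (1,2-dichlorobenzene, 160–180 °C) and should pass through the diazene-bridged chloro cycloadduct F5 to methyl (5R)-3-chloro-5-octyl-5,6,7,8-tetrahydroquinoline-2-carboxylate F6 with loss of dinitrogen. Palladium-catalysed C–O coupling of this chloride with methanol (Pd2(dba)3, tBuBrettPhos, Cs2CO3, MeOH/toluene, 80 °C) would then give 22, where the route is rejoined.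

Step 19. Methylation may go partly to the C4 oxygen instead of the N-oxygen (poor site selectivity of the ambident anion), and the hydrogenolysis before it may over-reduce the N–O bond. The fallback for step 19 sets out from 27 and fixes the methyl on the N-oxide oxygen before the pyridone is unmasked. MeOTf (CH2Cl2, 0 °C) would alkylate the only strongly nucleophilic oxygen to give (5R)-4-(benzyloxy)-2-(hydroxymethyl)-1,3-dimethoxy-5-octyl-5,6,7,8-tetrahydroquinolin-1-ium trifluoromethanesulfonate F7, from which NaI (acetone, rt) would remove the benzyl group by SN2 attack at the benzylic carbon of the 4-alkoxypyridinium. This would give the target 29 directly and replace steps 18 and 19.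

**Further compounds**

F1 | step 9 | methyl (5R)-5-ethynyltridecanoate | CCCCCCCC[C@H](CCCC(=O)OC)C#C
F2 | step 9 | (5R)-5-ethynyltridecanoic acid | CCCCCCCC[C@H](CCCC(=O)O)C#C
F3 | step 9 | dimethyl 2-[(5R)-5-ethynyltridecanamido]propanedioate | CCCCCCCC[C@H](CCCC(=O)NC(C(=O)OC)C(=O)OC)C#C
F4 | step 9 | dimethyl 2-[(5R)-5-ethynyltridecanethioamido]propanedioate | CCCCCCCC[C@H](CCCC(=S)NC(C(=O)OC)C(=O)OC)C#C
F5 | step 13 | diazene-bridged chloro cycloadduct | CCCCCCCC[C@@H]1CCCC23N=NC(Cl)(C=C12)C(C(=O)OC)=N3
F6 | step 13 | methyl (5R)-3-chloro-5-octyl-5,6,7,8-tetrahydroquinoline-2-carboxylate | CCCCCCCC[C@@H]1CCCc2c1cc(Cl)c(C(=O)OC)n2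
F7 | step 19 | (5R)-4-(benzyloxy)-2-(hydroxymethyl)-1,3-dimethoxy-5-octyl-5,6,7,8-tetrahydroquinolin-1-ium trifluoromethanesulfonate | CCCCCCCC[C@@H]1CCCc2c1c(OCc3ccccc3)c(OC)c(CO)[n+]2OC.[O-]S(=O)(=O)C(F)(F)F
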